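Atom labels follow drimane numbering throughout: ring A is C1, C2, C3, C4, C5, C10; ring B is C5, C6, C7, C8, C9, C10; C11 is the CH2O carbon on C9; C12 is the methyl on C8. Compounds 1–24 are those of the route below.

## The problem

Target 24 is a trans-fused decalin with a C3 ketone beside the C4 gem-dimethyl group, a C7=C8 alkene carrying C12, an angular methyl on C10 and a C9–CH2–O link to umbelliferone. It has three stereocentres, (5S,9S,10R): H-5 and the C10 methyl are trans, and C11 lies on the face opposite the C10 methyl, pseudo-axial on ring B. That is the less stable placement at C9, so equilibration cannot set it and a kinetic, face-specific bond formation is needed. C10 is quaternary and must be made as one enantiomer; once fixed it can direct C5 through the ring fusion, and a C7 oxygen can relay its face to C9 across C8. The coumarin lactone does not survive hydroxide, hydride or organolithium reagents, so it has to arrive last. The C7=C8 alkene can migrate under strong acid, and the C3 ketone must be masked whenever strong base is used. With C11 set aside, ring B is a 2-methylcyclohexenone (C7 carbonyl, C8=C9) whose γ-carbon C10 is quaternary, which is the pattern left by an aldehyde–enone annulation with C9 as the aldehyde carbon. Because C4 is quaternary and C3 is a carbonyl, a single chain C9–C10–C1–C2–C3–C4–C5–C6–C7–C8 has only one pair of bonds, C5–C10 and C8–C9, by which it can fold productively.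

## Retrosynthesis

**Aryl ether and C3 mask (24 ⇒ 23 ⇒ 21 + 22).** The C11–O bond is cut and C3 is masked as a dioxolane. This places the base-sensitive coumarin 22 at the end and leaves a neutral Mitsunobu coupling as the forward step. Cutting O–aryl instead is kept in reserve. Alcohol 21 carries all three stereocentres but no aromatic part. The forward steps must displace at a β-branched primary carbinol and free the ketone without moving the alkene.

**C9–C11 (21 ⇒ 20 ⇒ 19).** The C9–C11 bond is cut as a Still–Wittig [2,3] shift of the stannylmethyl ether 20 of allylic alcohol 19. Conjugate addition of a one-carbon nucleophile to an enone, or olefination of a C9 ketone, would be intermolecular attacks beside the quaternary C10. The sigmatropic route is intramolecular, forms the C7=C8 alkene in the same event and transfers the C7 configuration to C9. The precursor trades the C9 stereocentre for a carbinol one reduction away from an enone. The forward reaction requires the 7-hydroxyl trans to the C10 methyl.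

**Oxidation level (19 ⇒ 18 ⇒ 17).** These are functional-group changes only. The C3 ketone of 17 is ketalized selectively, and the enone of 18 is reduced from the face that carries the C10 methyl. That face is opposite to the usual axial hydride approach, so reagent control is asked of the reduction.

**Both rings (17 ⇒ 15, through 16).** C5–C10 and C8–C9 are cut together: a Michael addition of the C9 aldehyde α-carbon to the C5–C6–C7 enone, and an aldol condensation of C8 onto C9. Against cuts that keep one ring (ring expansion, cycloaddition onto ring A, transannular closure), this removes both rings and both stereocentres at once. What remains is the achiral-in-effect chain 15, whose single stereocentre is erased in the enamine. The forward step must join a quaternary donor carbon to a β-carbon beside the quaternary C4 with control of the enantioface and of the ring fusion.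

**Enone (15 ⇒ 14 ⇒ 12 + 13).** The C5=C6 bond is cut by a Wittig disconnection after masking C9 as a dioxolane. An aldol route to this enone would have to choose among three enolizable positions. Aldehyde 12 cannot enolize and ylide 13 is commercial. The forward reaction needs only aldehyde-over-ketone selectivity and (E) geometry.

**C3–C4 (12 ⇒ 7 + 9, through 10 and 11; 9 ⇐ 8).** The C3–C4 bond is cut as acylation of the isobutyraldehyde enamine 9 by the acid chloride 10 of salt 7. This creates the quaternary C4 with both flanking carbonyls at the right oxidation level in one step. Double methylation of a β-keto aldehyde would suffer O-alkylation and cleavage. The forward reaction must keep the acetal intact.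

**C1–C2 (7 ⇐ 6 ⇐ 5 ⇐ 1 + 2).** The C1–C2 bond is cut as a Stork enamine Michael addition of propanal 1 to methyl acrylate 2, followed by acetalization and saponification. All carbons of the chain then come from four commodity chemicals.

## Roads not taken

Alternative 1: Here C8 is excised, so the core is a trans-fused hydrindane. Its silyl enol ether A1 (C9(OSiMe3)=C7) would take up dibromocarbene, and opening of the bromocyclopropane would insert C8 to give the bromo enone A2. The merit is real: the ring fusion and C10 rest on well-proven annulation and reductive-alkylation chemistry, which is more secure than step 8 of the chosen plan. The weakness lies at C9 and C8. A2 has a C9 ketone beside the quaternary C10, C12 must be added by cross-coupling at the bromide, and C11 by olefination of a very hindered ketone. The C9 hydrogen would then be delivered anti to the C10 methyl, which places C11 cis to that methyl, the wrong epimer for 24. The chosen plan offers against it a route that sets C9 from C7 with the required sense, and a shorter line to the core.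

Alternative 2: Here C9–C10 and C7–C8 are cut as an intramolecular Diels–Alder reaction of triene A3, whose crotonate is tethered through the C3 oxygen, giving bridged lactone A4. In one respect this is better than the chosen plan: the tether forces C11 onto the face opposite the C10 methyl and sets C9 and C10 together, with C11 and C12 already in place. The chosen plan needs three steps (10–12) for the same result. Its weak points are the diene and the outcome. The diene terminus C10 is fully substituted, the dienophile is a β-methyl ester held in a seven-membered lactone-forming tether, and the alkene emerges at C5=C6. C5 would still need hydrogen from the correct face, the C8 stereocentre would have to be destroyed, and unsaturation would have to be rebuilt at C7=C8 where no handle remains. A3 also needs its own enantioselective synthesis. The chosen plan offers against it the direct formation of ring B at the right oxidation level with C5 already set.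

Alternative 3: Here C5–C10 is cut across a ten-membered ring. Hydrogen-atom transfer (Fe(acac)3, PhSiH3) to the exocyclic methylene of macrocycle A5 gives a tertiary C10 radical that adds to C5 of the (E)-enone and yields A6. Radical conjugate addition of this kind is better precedented for joining a quaternary carbon to a hindered neighbour than the polar Michael step of the chosen plan, and this advantage is conceded. The cost is the substrate and the product. A5 is a medium ring with two stereocentres that must be built and closed. A6 is saturated at C8–C9, so the enone of 17 still has to be made by dehydrogenation before the same endgame can begin, and the C3 silyl ether must later be removed and oxidized. The chosen plan offers against it a six-step, acyclic precursor from commodity chemicals and absolute control by a catalyst instead of by resident stereocentres.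

Key step: step 8

Assumption: the cinchona-derived amine is used as the pseudoenantiomer that delivers the (5S,10S) series.

Step 1
Reactants: 1 propanal; 2 methyl acrylate
Product: 5 methyl 4-methyl-5-oxopentanoate, via (E)-1-(prop-1-en-1-yl)pyrrolidine 3 (not isolated), via methyl 4-methyl-5-(pyrrolidin-1-yl)pent-4-enoate 4 (not isolated)
Conditions: pyrrolidine, K2CO3, 0 °C; filter; 2, MeCN, 80 °C; then AcOH, H2O, 23 °C
Reagents that add atoms: water, O
Why: Stork enamine Michael addition: the propanal enamine adds to the acrylate β-carbon and hydrolysis returns the aldehyde; the adduct enamine 4 is more substituted and less reactive, which limits double alkylation. The stereocentre is racemic and is erased in step 8.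

Step 2
Reactants: 5 methyl 4-methyl-5-oxopentanoate
Product: 6 methyl 4-(1,3-dioxolan-2-yl)pentanoate
Conditions: HOCH2CH2OH (1.2 equiv), p-TsOH·H2O (cat.), benzene, reflux, azeotropic water removal
Reagents that add atoms: ethylene glycol, OCCO
Why: Acid-catalysed acetalization; the aldehyde reacts far faster than the methyl ester transesterifies with a near-stoichiometric amount of diol.

Step 3
Reactants: 6 methyl 4-(1,3-dioxolan-2-yl)pentanoate
Product: 7 potassium 4-(1,3-dioxolan-2-yl)pentanoate
Conditions: KOH (1.0 equiv), MeOH, H2O, 23 °C; evaporate; dry by toluene azeotrope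
Reagents that add atoms: potassium hydroxide, [K+].[OH-]
Why: Saponification; the dioxolane is stable to base, and isolating the dry salt means the acetal never meets a free acid.

Step 4
Reactants: 8 2-methylpropanal (isobutyraldehyde)
Product: 9 4-(2-methylprop-1-en-1-yl)morpholine
Conditions: morpholine, p-TsOH·H2O (cat.), toluene, reflux, azeotropic water removal; distil
Reagents that add atoms: morpholine, C1COCCN1
Why: Enamine condensation of an α-branched aldehyde with a secondary amine; only one enamine is possible and it is distillable.

Step 5
Reactants: 7 potassium 4-(1,3-dioxolan-2-yl)pentanoate; 9 4-(2-methylprop-1-en-1-yl)morpholine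
Product: 12 6-(1,3-dioxolan-2-yl)-2,2-dimethyl-3-oxoheptanal, via 4-(1,3-dioxolan-2-yl)pentanoyl chloride 10 (not isolated), via 4-[6-(1,3-dioxolan-2-yl)-2,2-dimethyl-3-oxoheptylidene]morpholin-4-ium chloride 11 (not isolated)
Conditions: (COCl)2, DMF (cat.), CH2Cl2, 0 °C; then 9, Et2O, 35 °C; then H2O, 0 to 23 °C, brief
Reagents that add atoms: water, O
Why: The carboxylate salt and oxalyl chloride give the acid chloride without free HCl, and Stork acylation of the enamine at carbon gives an iminium salt that has no proton to lose, so no amine base (and no ketene) is involved. Short, weakly acidic hydrolysis frees the quaternary β-keto aldehyde while avoiding the nucleophilic base that would cleave it by retro-Claisen attack.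

Step 6
Reactants: 12 6-(1,3-dioxolan-2-yl)-2,2-dimethyl-3-oxoheptanal; 13 1-(triphenylphosphoranylidene)butan-2-one
Product: 14 (4E)-10-(1,3-dioxolan-2-yl)-6,6-dimethylundec-4-ene-3,7-dione
Conditions: toluene, 90 °C
Reagents that add atoms: none
Why: Wittig olefination with a keto-stabilized ylide, which reacts with the aldehyde and not the ketone and gives the (E)-enone; the aldehyde is non-enolizable and is activated by the neighbouring acyl group.

Step 7
Reactants: 14 (4E)-10-(1,3-dioxolan-2-yl)-6,6-dimethylundec-4-ene-3,7-dione
Product: 15 (7E)-2,6,6-trimethyl-5,9-dioxoundec-7-enal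
Conditions: 1 M HCl, THF, 23 °C
Reagents that add atoms: water, O
Why: Acid-catalysed acetal hydrolysis; no pair of carbonyls in 15 can close a five- or six-membered aldol ring without the amine, so the keto aldehyde can be isolated and used at once.

Step 8
Reactants: 15 (7E)-2,6,6-trimethyl-5,9-dioxoundec-7-enal
Product: 17 (5S,10S)-11-nordrim-8-ene-3,7-dione, via (1R,2S)-1,3,3-trimethyl-4-oxo-2-(2-oxobutyl)cyclohexane-1-carbaldehyde 16 (not isolated)
Conditions: 9-amino-9-deoxy-epi-quinidine or 9-amino-9-deoxy-epi-quinine (C20H25N3O, 20 mol %; the one that gives the (5S,10S) product), CF3CO2H (40 mol %), toluene, 50 °C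
Reagents that add atoms: none
Why: Proposed new method: the primary amine condenses with the aldehyde of 15 and the imine tautomerizes to the secondary enamine, which erases the chain stereocentre; the enamine carbon C10 then adds to the enone β-carbon C5, the enone being activated by the protonated quinuclidine or by a second catalyst molecule as its iminium ion, and hydrolysis gives 16. The ethyl ketone of 16 next forms its enamine or enol toward C8 and condenses with the now non-enolizable C9 aldehyde; loss of water gives the conjugated enone 17 and pulls 16 out of the Michael equilibrium. The closest known reaction types are the amine-catalysed Robinson annulation of α-branched aldehydes with vinyl ketones to 4,4-disubstituted cyclohexenones and the amine-catalysed intramolecular Michael addition of aldehydes to tethered enones; new here is the union of a quaternary donor carbon with a β-carbon that has a quaternary neighbour. Ring A closes by a 6-exo-trig Michael addition with both reacting double bonds outside the forming ring, and ring B by a 6-(enolendo)-exo-trig aldol addition followed by dehydration. C10 is set by the face of the catalyst-bound enamine that the chiral amine leaves open; C5 is set relative to C10 by a chair transition state in which the (E)-enone arm and the nitrogen-bearing C9 arm are both pseudo-equatorial and the small C10 methyl is axial, which gives the trans fusion. The step needs enamine formation at the aldehyde only, which its higher electrophilicity and lower hindrance secure, and it needs a single irreversible aldol path: C4 and C10 are quaternary, and enolization of C7 toward C6 or of C3 toward C2 can lead only to four-membered or bridged aldols that cannot dehydrate without a bridgehead alkene and so revert. The C4 gem-dimethyl group favours the folded chain by the gem-dialkyl effect.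

Step 9
Reactants: 17 (5S,10S)-11-nordrim-8-ene-3,7-dione
Product: 18 (5S,10S)-3,3-(ethylenedioxy)-11-nordrim-8-en-7-one
Conditions: HOCH2CH2OH, p-TsOH·H2O (cat.), benzene, reflux, azeotropic water removal
Reagents that add atoms: ethylene glycol, OCCO
Why: Selective ketalization of the saturated ketone: the enone is less electrophilic and its usual deconjugative ketalization is closed because C10 bears no hydrogen. Bicyclic enediones with a saturated ketone beside a quaternary carbon show the same selectivity.

Step 10
Reactants: 18 (5S,10S)-3,3-(ethylenedioxy)-11-nordrim-8-en-7-one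
Product: 19 (5S,7S,10S)-3,3-(ethylenedioxy)-11-nordrim-8-en-7-ol
Conditions: (R)-2-methyl-CBS-oxazaborolidine (0.5 equiv), catecholborane, toluene, −78 °C; then MeOH, aq NaOH
Reagents that add atoms: none
Why: Corey–Bakshi–Shibata reduction gives clean 1,2-reduction; with the alkenyl arm C8 as the large group, the (R)-catalyst delivers hydride to the face of C7 that carries the C10 methyl and sets (7S), hydroxyl trans to that methyl. Reagent control is required because small hydrides prefer the opposite, axial approach.

Step 11
Reactants: 19 (5S,7S,10S)-3,3-(ethylenedioxy)-11-nordrim-8-en-7-ol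
Product: 20 (5S,7S,10S)-3,3-(ethylenedioxy)-7-[(tributylstannyl)methoxy]-11-nordrim-8-ene
Conditions: KH, 18-crown-6 (cat.), Bu3SnCH2I, THF, 0 to 23 °C
Reagents that add atoms: tributyl(iodomethyl)stannane, CCCC[Sn](CCCC)(CCCC)CI
Why: Williamson etherification of the potassium alkoxide with a primary iodide; no stereocentre is touched and the ketal is inert to base.

Step 12
Reactants: 20 (5S,7S,10S)-3,3-(ethylenedioxy)-7-[(tributylstannyl)methoxy]-11-nordrim-8-ene
Product: 21 (5S,9S,10R)-3,3-(ethylenedioxy)drim-7-en-11-ol
Conditions: n-BuLi, THF, −78 °C; then H2O
Reagents that add atoms: none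
Why: Still–Wittig [2,3]-sigmatropic rearrangement: tin–lithium exchange gives the α-alkoxymethyllithium, which bonds to C9 on the face from which the pseudo-axial C7–O bond departs, so C11 arrives trans to the C10 methyl (9S) and the C7=C8 alkene forms. The five-membered intramolecular transition state tolerates the quaternary neighbour C10; the C10 descriptor changes from S to R by priority only.

Step 13
Reactants: 21 (5S,9S,10R)-3,3-(ethylenedioxy)drim-7-en-11-ol; 22 7-hydroxy-2H-chromen-2-one (umbelliferone)
Product: 23 7-{[(5S,9S,10R)-3,3-(ethylenedioxy)drim-7-en-11-yl]oxy}-2H-chromen-2-one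
Conditions: PPh3, DIAD, THF, 0 to 23 °C
Reagents that add atoms: none
Why: Mitsunobu etherification of a primary alcohol with an acidic phenol (pKa about 8) under neutral conditions that spare the lactone and the ketal; no stereocentre is involved.

Step 14
Reactants: 23 7-{[(5S,9S,10R)-3,3-(ethylenedioxy)drim-7-en-11-yl]oxy}-2H-chromen-2-one
Product: 24 7-{[(5S,9S,10R)-3-oxodrim-7-en-11-yl]oxy}-2H-chromen-2-one
Conditions: 1 M HCl, THF, 23 °C
Reagents that add atoms: water, O
Why: Acid-catalysed ketal hydrolysis, fast because it relieves strain beside the gem-dimethyl group and mild enough to leave the trisubstituted alkene, the aryl ether and the lactone untouched.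

## Compound list

1 | propanal | CCC=O | starting material
2 | methyl acrylate | C=CC(=O)OC | starting material
3 | (E)-1-(prop-1-en-1-yl)pyrrolidine | C/C=C/N1CCCC1 | intermediate
4 | methyl 4-methyl-5-(pyrrolidin-1-yl)pent-4-enoate | COC(=O)CCC(C)=CN1CCCC1 | intermediate
5 | methyl 4-methyl-5-oxopentanoate (racemic) | COC(=O)CCC(C)C=O | intermediate
6 | methyl 4-(1,3-dioxolan-2-yl)pentanoate (racemic) | COC(=O)CCC(C)C1OCCO1 | intermediate
7 | potassium 4-(1,3-dioxolan-2-yl)pentanoate (racemic) | [K+].[O-]C(=O)CCC(C)C1OCCO1 | intermediate
8 | 2-methylpropanal (isobutyraldehyde) | CC(C)C=O | starting material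
9 | 4-(2-methylprop-1-en-1-yl)morpholine | CC(C)=CN1CCOCC1 | intermediate
10 | 4-(1,3-dioxolan-2-yl)pentanoyl chloride (racemic) | ClC(=O)CCC(C)C1OCCO1 | intermediate
11 | 4-[6-(1,3-dioxolan-2-yl)-2,2-dimethyl-3-oxoheptylidene]morpholin-4-ium chloride (racemic) | [Cl-].O=C(CCC(C)C1OCCO1)C(C)(C)C=[N+]1CCOCC1 | intermediate
12 | 6-(1,3-dioxolan-2-yl)-2,2-dimethyl-3-oxoheptanal (racemic) | O=CC(C)(C)C(=O)CCC(C)C1OCCO1 | intermediate
13 | 1-(triphenylphosphoranylidene)butan-2-one | CCC(=O)C=P(c1ccccc1)(c1ccccc1)c1ccccc1 | starting material
14 | (4E)-10-(1,3-dioxolan-2-yl)-6,6-dimethylundec-4-ene-3,7-dione (racemic) | CCC(=O)/C=C/C(C)(C)C(=O)CCC(C)C1OCCO1 | intermediate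
15 | (7E)-2,6,6-trimethyl-5,9-dioxoundec-7-enal (racemic at C2) | CCC(=O)/C=C/C(C)(C)C(=O)CCC(C)C=O | intermediate
16 | (1R,2S)-1,3,3-trimethyl-4-oxo-2-(2-oxobutyl)cyclohexane-1-carbaldehyde | O=C[C@]1(C)CCC(=O)C(C)(C)[C@H]1CC(=O)CC | intermediate
17 | (5S,10S)-11-nordrim-8-ene-3,7-dione; trans-fused; (4aS,8aS)-3,4a,8,8-tetramethyl-4a,5,6,8a-tetrahydronaphthalene-2,7(1H,8H)-dione | CC1=C[C@]2(C)CCC(=O)C(C)(C)[C@H]2CC1=O | intermediate
18 | (5S,10S)-3,3-(ethylenedioxy)-11-nordrim-8-en-7-one | CC1=C[C@]2(C)CCC3(OCCO3)C(C)(C)[C@H]2CC1=O | intermediate
19 | (5S,7S,10S)-3,3-(ethylenedioxy)-11-nordrim-8-en-7-ol; 7-OH trans to the C10 methyl | CC1=C[C@]2(C)CCC3(OCCO3)C(C)(C)[C@H]2C[C@@H]1O | intermediate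
20 | (5S,7S,10S)-3,3-(ethylenedioxy)-7-[(tributylstannyl)methoxy]-11-nordrim-8-ene | CC1=C[C@]2(C)CCC3(OCCO3)C(C)(C)[C@H]2C[C@@H]1OC[Sn](CCCC)(CCCC)CCCC | intermediate
21 | (5S,9S,10R)-3,3-(ethylenedioxy)drim-7-en-11-ol; C11 trans to the C10 methyl | CC1=CC[C@@H]2C(C)(C)C3(OCCO3)CC[C@@]2(C)[C@H]1CO | intermediate
22 | 7-hydroxy-2H-chromen-2-one (umbelliferone) | Oc1ccc2ccc(=O)oc2c1 | starting material
23 | 7-{[(5S,9S,10R)-3,3-(ethylenedioxy)drim-7-en-11-yl]oxy}-2H-chromen-2-one | CC1=CC[C@@H]2C(C)(C)C3(OCCO3)CC[C@@]2(C)[C@H]1COc1ccc2ccc(=O)oc2c1 | intermediate
24 | 7-{[(5S,9S,10R)-3-oxodrim-7-en-11-yl]oxy}-2H-chromen-2-one; 7-{[(1S,4aS,8aR)-2,5,5,8a-tetramethyl-6-oxo-1,4,4a,5,6,7,8,8a-octahydronaphthalen-1-yl]methoxy}-2H-chromen-2-one | CC1=CC[C@@H]2C(C)(C)C(=O)CC[C@@]2(C)[C@H]1COc1ccc2ccc(=O)oc2c1 | target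

## Step count and least certain steps

Total: 14 steps. Longest linear sequence: 13 steps (steps 1–3 and 5–14, from propanal); step 4 is a one-step side branch.

**Step 8 (key step).** The Michael addition may stall, because the enamine of an α-branched aldehyde is a weak nucleophile and C5 is shielded by the C4 gem-dimethyl group; the amine is then diverted into unproductive imines and the aldehyde is lost to slow intermolecular condensation. Closure through a chair with the C9 arm axial would give the cis fusion, and enantioface discrimination may be poor because the two α-substituents of the enamine (methyl and CH2) are similar in size.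

The fallback sets out from 15 and comes back at 19. It gives up ring formation as the source of absolute configuration and uses stoichiometric, classical Stork annulation followed by a resolution. This replaces the catalytic asymmetric induction but forms the same C5–C10 bond, so it helps less if the failure is steric. Compound 15 is condensed with one equivalent of pyrrolidine to the enamine (4E)-6,6,10-trimethyl-11-(pyrrolidin-1-yl)undeca-4,10-diene-3,7-dione F1. Heating in toluene at 110 °C effects the enamine–enone cyclization, and aqueous AcOH/NaOAc at 80 °C then hydrolyses the product and completes the aldol condensation to racemic trans-11-nordrim-8-ene-3,7-dione F2. Ketalization as in step 9 gives racemic 3,3-(ethylenedioxy)-11-nordrim-8-en-7-one F3. The reagent-controlled reduction of step 10 then turns the two enantiomers into diastereomers: 19 from the (5S,10S) half, and (5R,7S,10R)-3,3-(ethylenedioxy)-11-nordrim-8-en-7-ol F4 from the other half. The two are separated by chromatography.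

**Step 10.** Facial selectivity may be poor, because the catalyst must overrule the intrinsic preference of the cyclohexenone for axial hydride delivery from the face opposite the C10 methyl. The fallback sets out from 18 and comes back at 19. Luche reduction (NaBH4, CeCl3·7H2O, MeOH, −78 °C) follows the intrinsic preference and gives (5S,7R,10S)-3,3-(ethylenedioxy)-11-nordrim-8-en-7-ol F5. Mitsunobu inversion with 4-nitrobenzoic acid (PPh3, DIAD, toluene) gives (5S,7S,10S)-3,3-(ethylenedioxy)-11-nordrim-8-en-7-yl 4-nitrobenzoate F6. Methanolysis (K2CO3, MeOH) releases 19.

**Step 12.** The α-alkoxymethyllithium may undergo 1,2-shift or be protonated before it reaches C9, whose approach is crowded by C1 and the quaternary C10. The fallback sets out from 18 and comes back at 21, and replaces the sigmatropic transfer by a polar conjugate addition.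
- CuI-catalysed addition of (isopropoxydimethylsilyl)methylmagnesium chloride (THF, −40 °C) should occur axially at C9, anti to the angular methyl. The enolate is trapped with N-(5-chloropyridin-2-yl)bis(trifluoromethanesulfonyl)imide to give (5S,9R,10R)-3,3-(ethylenedioxy)-11-[isopropoxy(dimethyl)silyl]drim-7-en-7-yl trifluoromethanesulfonate F7.
- Reduction of the enol triflate with formate (Pd(OAc)2, PPh3, HCO2H, Bu3N, DMF, 60 °C) gives (5S,9S,10R)-3,3-(ethylenedioxy)-11-[isopropoxy(dimethyl)silyl]drim-7-ene F8.
- Tamao oxidation (KF, KHCO3, H2O2, THF/MeOH) gives 21.

**Step 13.** Displacement of the oxyphosphonium group at C11 may be slow, since this carbon is β-branched, axial and next to the quaternary C10; the activated betaine is then consumed by side alkylation. The fallback sets out from 22 and 21 and comes back at 23, and forms the O–aryl bond instead of the C11–O bond. Umbelliferone 22 is converted with Tf2O and pyridine (CH2Cl2, 0 °C) into 2-oxo-2H-chromen-7-yl trifluoromethanesulfonate F9. This is coupled with alcohol 21 by C–O cross-coupling (Pd(OAc)2, a bulky di-tert-butyl biarylphosphine such as RockPhos, Cs2CO3, toluene, 90 °C) to give 23.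

## Further compounds

F1 | step 8 | (4E)-6,6,10-trimethyl-11-(pyrrolidin-1-yl)undeca-4,10-diene-3,7-dione | CCC(=O)/C=C/C(C)(C)C(=O)CCC(C)=CN1CCCC1
F2 | step 8 | racemic trans-11-nordrim-8-ene-3,7-dione (both enantiomers) | CC1=C[C@]2(C)CCC(=O)C(C)(C)[C@H]2CC1=O.CC1=C[C@@]2(C)CCC(=O)C(C)(C)[C@@H]2CC1=O
F3 | step 8 | racemic trans-3,3-(ethylenedioxy)-11-nordrim-8-en-7-one (both enantiomers) | CC1=C[C@]2(C)CCC3(OCCO3)C(C)(C)[C@H]2CC1=O.CC1=C[C@@]2(C)CCC3(OCCO3)C(C)(C)[C@@H]2CC1=O
F4 | step 8 | (5R,7S,10R)-3,3-(ethylenedioxy)-11-nordrim-8-en-7-ol | CC1=C[C@@]2(C)CCC3(OCCO3)C(C)(C)[C@@H]2C[C@@H]1O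
F5 | step 10 | (5S,7R,10S)-3,3-(ethylenedioxy)-11-nordrim-8-en-7-ol | CC1=C[C@]2(C)CCC3(OCCO3)C(C)(C)[C@H]2C[C@H]1O
F6 | step 10 | (5S,7S,10S)-3,3-(ethylenedioxy)-11-nordrim-8-en-7-yl 4-nitrobenzoate | CC1=C[C@]2(C)CCC3(OCCO3)C(C)(C)[C@H]2C[C@@H]1OC(=O)c1ccc(cc1)[N+](=O)[O-]
F7 | step 12 | (5S,9R,10R)-3,3-(ethylenedioxy)-11-[isopropoxy(dimethyl)silyl]drim-7-en-7-yl trifluoromethanesulfonate | CC1=C(OS(=O)(=O)C(F)(F)F)C[C@@H]2C(C)(C)C3(OCCO3)CC[C@@]2(C)[C@H]1C[Si](C)(C)OC(C)C
F8 | step 12 | (5S,9S,10R)-3,3-(ethylenedioxy)-11-[isopropoxy(dimethyl)silyl]drim-7-ene | CC1=CC[C@@H]2C(C)(C)C3(OCCO3)CC[C@@]2(C)[C@H]1C[Si](C)(C)OC(C)C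
F9 | step 13 | 2-oxo-2H-chromen-7-yl trifluoromethanesulfonate | O=c1ccc2ccc(OS(=O)(=O)C(F)(F)F)cc2o1
A1 | alternative 1 | trimethylsilyl enol ether of the trans-fused C3-ketal hydrindanone (ring B without C8; C9(OSiMe3)=C7) | C[Si](C)(C)OC1=CC[C@@H]2C(C)(C)C3(OCCO3)CC[C@@]12C
A2 | alternative 1 | 8-bromo-11,12-dinordrim-7-en-9-one C3 ethylene ketal | O=C1C(Br)=CC[C@@H]2C(C)(C)C3(OCCO3)CC[C@@]12C
A3 | alternative 2 | (1S)-2,2,4-trimethyl-3-vinylcyclohex-3-en-1-yl (E)-but-2-enoate | C/C=C/C(=O)O[C@H]1CCC(C)=C(C=C)C1(C)C
A4 | alternative 2 | bridged lactone cycloadduct with the C5=C6 alkene (C11 carbonyl lactonized to the C3 oxygen) | C[C@@H]1CC=C2C(C)(C)[C@@H]3CC[C@@]2(C)[C@H]1C(=O)O3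
A5 | alternative 3 | ten-membered (E)-enone with exocyclic methylene at C10, C3 tert-butyldimethylsilyl ether and C8 methyl | C=C1CC[C@@H](O[Si](C)(C)C(C)(C)C)C(C)(C)/C=C/C(=O)[C@H](C)C1
A6 | alternative 3 | trans-fused 3-(tert-butyldimethylsilyloxy)-11-nordriman-7-one | C[C@@H]1C[C@]2(C)CC[C@@H](O[Si](C)(C)C(C)(C)C)C(C)(C)[C@H]2CC1=O
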